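**Retrosynthetic overview**

1. 21 ⇐ 20 (reduction at C3) ⇐ 17 (bromination at C4) ⇐ 16 (C9 OH to Br) ⇐ 15 (chloride opening at C10) ⇐ 14 (epoxidation of C9=C10).
2. 14 ⇐ 13 ⇐ 10 ⇐ 9 ⇐ 8: ketal hydrolysis, reductive 1,3-transposition of the ring B enone, protodesilylation.
3. Key disconnection of 8 at C9–C10 and C7–C8 gives spirocyclobutanone 6 and 1-(trimethylsilyl)propyne 7. It rests on ring B: the spiro carbon C6 carries two CH2 groups, C7 and C11, that differ only in what follows them (C8H2 against C10HCl), so both can sit in a 3,3-disubstituted cyclobutanone whose carbonyl carbon becomes C10.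
4. 6 ⇐ 5 ⇐ 3 ⇐ 2 ⇐ 1: dichloroketene [2+2] and dechlorination on the exocyclic diene made from ketoisophorone.
5. Ring order: ring A comes with ketoisophorone, the four-membered ring is added in step 3, and ring B is made from it by two-carbon expansion in step 5.

Key step: step 5

Remark 1: names use the numbering C1 (methyl-bearing sp2 carbon of ring A), C2, C3 (oxygen-bearing), C4, C5 (CMe2), C6 (spiro), C7, C8, C9 (methyl-bearing carbon of ring B), C10, C11.
Remark 2: the sense of induction of the chiral ligand in step 5 cannot be predicted, so the ligand antipode that delivers (6R)-8 is assumed to be used.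
Remark 3: 5 is racemic and loses its stereocentre in step 4; the C=N geometry of 10 and the transient C10 centre of 11 and 12 are left undefined because they are destroyed in step 8.

**Route**

Step 1
Reactants: 1 ketoisophorone
Product: 2 7,9,9-trimethyl-1,4-dioxaspiro[4.5]dec-6-en-8-one
Conditions: ethylene glycol, p-TsOH (cat.), benzene, reflux, Dean–Stark
Reagents that add atoms: ethylene glycol, OCCO
Why: Acid-catalysed ketalisation takes only the carbonyl flanked by CH and CH2, because the other one sits between CMe2 and the methyl-bearing sp2 carbon, and the alkene stays conjugated to the free ketone so it does not migrate.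

Step 2
Reactants: 2 7,9,9-trimethyl-1,4-dioxaspiro[4.5]dec-6-en-8-one
Product: 3 7,9,9-trimethyl-8-methylidene-1,4-dioxaspiro[4.5]dec-6-ene
Conditions: Ph3PCH3Br, KOtBu, toluene, 90 °C
Reagents that add atoms: methyltriphenylphosphonium bromide, C[P+](c1ccccc1)(c1ccccc1)c1ccccc1.[Br-]
Why: Wittig methylenation under the forcing conditions used for hindered ketones should work because 2 cannot enolise (quaternary carbon on one side, sp2 carbon on the other, ketal carbon at the γ position), so only 1,2-addition of the ylide is open.

Step 3
Reactants: 3 7,9,9-trimethyl-8-methylidene-1,4-dioxaspiro[4.5]dec-6-ene; 4 trichloroacetyl chloride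
Product: 5 rac-1,1-dichloro-5,9,9-trimethylspiro[3.5]non-5-ene-2,7-dione 7-ethylene ketal
Conditions: Zn (activated), DME, Et2O, ultrasound, 20 °C
Reagents that add atoms: none
Why: Dichloroketene–alkene [2+2] cycloaddition places the ketene carbonyl carbon on the terminal CH2 of the diene (the most nucleophilic and least hindered carbon) and CCl2 on the ring carbon, which gives the 3,3-disubstituted cyclobutanone pattern, while DME ties up ZnCl2 so the ketal survives.

Step 4
Reactants: 5 rac-1,1-dichloro-5,9,9-trimethylspiro[3.5]non-5-ene-2,7-dione 7-ethylene ketal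
Product: 6 5,9,9-trimethylspiro[3.5]non-5-ene-2,7-dione 7-ethylene ketal
Conditions: Zn, NH4Cl, MeOH, 23 °C
Reagents that add atoms: none
Why: Zinc-mediated reductive dechlorination of the α,α-dichloroketone runs under nearly neutral conditions that spare ketal and alkene and returns a cyclobutanone whose two CH2 groups are enantiotopic.

Step 5
Reactants: 6 5,9,9-trimethylspiro[3.5]non-5-ene-2,7-dione 7-ethylene ketal; 7 1-(trimethylsilyl)propyne
Product: 8 (6R)-1,5,5,9-tetramethyl-8-(trimethylsilyl)spiro[5.5]undeca-1,8-diene-3,10-dione 3-ethylene ketal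
Conditions: 7 (3 equiv), Ni(cod)2 (10 mol %), BINOL N,N-bis(1-phenylethyl)phosphoramidite (20 mol %; diastereomer with the axis unlike both benzylic centres, as the antipode that furnishes (6R)-8), toluene, 90 °C
Reagents that add atoms: none
Why: Proposed new method: zerovalent nickel couples the cyclobutanone C=O with the alkyne by oxidative cyclisation to an oxanickelacyclopentene in which the carbonyl carbon (C10) is bonded to the methyl-bearing alkyne carbon (C9) and nickel to the silyl-bearing carbon (C8), strain-driven β-carbon elimination then cleaves one C10–CH2 bond, and C(sp3)–C(sp2) reductive elimination joins that CH2 (C7) to C8. The closest known reactions are the nickel/phosphine-catalysed intermolecular [4+2] ring expansion of 3,3-disubstituted cyclobutanones with internal alkynes and the nickel/phosphoramidite-catalysed enantioselective intramolecular alkene insertion into cyclobutanones; an enantioselective intermolecular alkyne insertion that desymmetrises a spiro cyclobutanone has not been shown. Ring B is closed not by an exo or endo cyclisation but by two-carbon expansion of the four-membered ring through a seven-membered nickelacycle. The only new stereocentre, C6, is set by the chiral ligand on nickel, which decides which of the two enantiotopic C10–CH2 bonds undergoes β-carbon elimination. The step needs regioselective alkyne insertion, which silicon secures by ending on the nickel-bound carbon as in other nickel-mediated carbonyl–silylalkyne couplings, and it needs enantiotopic-bond selection, for which C6 offers two very different neighbours beside both breaking bonds (CMe2 with two out-of-plane methyl groups against the flat C(Me)=CH unit); the ketal masks the ring A enone that would otherwise couple with the alkyne.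

Step 6
Reactants: 8 (6R)-1,5,5,9-tetramethyl-8-(trimethylsilyl)spiro[5.5]undeca-1,8-diene-3,10-dione 3-ethylene ketal
Product: 9 (6S)-1,5,5,9-tetramethylspiro[5.5]undeca-1,8-diene-3,10-dione 3-ethylene ketal
Conditions: Bu4NF, THF/H2O, 50 °C
Reagents that add atoms: none
Why: Fluoride-induced protodesilylation of a vinylsilane is eased here by the conjugated carbonyl group, which inductively stabilises the charge developing at the β carbon, and the basic medium leaves the ketal and the spiro centre untouched.

Step 7
Reactants: 9 (6S)-1,5,5,9-tetramethylspiro[5.5]undeca-1,8-diene-3,10-dione 3-ethylene ketal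
Product: 10 C10 tosylhydrazone of 9
Conditions: TsNHNH2, EtOH, 60 °C
Reagents that add atoms: 4-methylbenzenesulfonohydrazide, Cc1ccc(cc1)S(=O)(=O)NN
Why: Condensation of the only free ketone with tosylhydrazide without added acid gives the α,β-unsaturated tosylhydrazone while the acid-labile ring A ketal stays in place.

Step 8
Reactants: 10 C10 tosylhydrazone of 9
Product: 13 (6S)-1,5,5,9-tetramethylspiro[5.5]undeca-1,9-dien-3-one ethylene ketal, via N-boryl tosylhydrazine 11 (not isolated), via allylic diazene 12 (not isolated)
Conditions: catecholborane, CHCl3, 0 °C; then NaOAc·3H2O, 60 °C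
Reagents that add atoms: none
Why: In this Kabalka reductive transposition catecholborane delivers hydride to the C=N carbon, acetate triggers loss of sulfinate to the allylic diazene, and retro-ene loss of N2 moves the alkene to C9=C10 and puts hydrogen on C8, so no new stereocentre arises.

Step 9
Reactants: 13 (6S)-1,5,5,9-tetramethylspiro[5.5]undeca-1,9-dien-3-one ethylene ketal
Product: 14 (6S)-1,5,5,9-tetramethylspiro[5.5]undeca-1,9-dien-3-one
Conditions: 1 M HCl, THF, 23 °C
Reagents that add atoms: water, O
Why: Mild aqueous acid hydrolysis of the dioxolane unmasks the conjugated ring A ketone, and the isolated trisubstituted alkene is stable under these conditions.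

Step 10
Reactants: 14 (6S)-1,5,5,9-tetramethylspiro[5.5]undeca-1,9-dien-3-one
Product: 15 (6S,9S,10R)-9,10-epoxy-1,5,5,9-tetramethylspiro[5.5]undec-1-en-3-one
Conditions: mCPBA, NaHCO3, CH2Cl2, 0 °C
Reagents that add atoms: 3-chloroperoxybenzoic acid, OOC(=O)c1cccc(Cl)c1
Why: Prilezhaev epoxidation takes the electron-rich ring B alkene and not the enone alkene, and the peracid is expected to attack the face of C9=C10 away from C1, the ring A carbon that stands axial on the ring B half-chair with its methyl group over the ring, as an axial homoallylic substituent directs attack on a cyclohexene.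

Step 11
Reactants: 15 (6S,9S,10R)-9,10-epoxy-1,5,5,9-tetramethylspiro[5.5]undec-1-en-3-one
Product: 16 (6S,9S,10S)-10-chloro-9-hydroxy-1,5,5,9-tetramethylspiro[5.5]undec-1-en-3-one
Conditions: Li2CuCl4, THF, 23 °C
Reagents that add atoms: dilithium tetrachlorocuprate, [Li+].[Li+].Cl[Cu-2](Cl)(Cl)Cl
Why: Nucleophilic epoxide opening by chloride at the secondary carbon C10 with inversion is the trans-diaxial (Fürst–Plattner) opening and at the same time the attack at the less substituted carbon, so Cl ends on the C1 side of ring B and the tertiary C9–O bond stays as it is.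

Step 12
Reactants: 16 (6S,9S,10S)-10-chloro-9-hydroxy-1,5,5,9-tetramethylspiro[5.5]undec-1-en-3-one
Product: 17 (6S,9S,10S)-9-bromo-10-chloro-1,5,5,9-tetramethylspiro[5.5]undec-1-en-3-one
Conditions: Me3SiBr, CH2Cl2, −40 to 0 °C
Reagents that add atoms: bromotrimethylsilane, C[Si](C)(C)Br
Why: Bromotrimethylsilane converts the tertiary alcohol into the bromide by ionisation, and because the C10–Cl bond of the diaxial chlorohydrin is antiperiplanar to the leaving group, the cation should be bridged by chlorine and bromide should enter at the tertiary carbon from the side the oxygen left (retention at C9, Br trans to Cl).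

Step 13
Reactants: 17 (6S,9S,10S)-9-bromo-10-chloro-1,5,5,9-tetramethylspiro[5.5]undec-1-en-3-one
Product: 20 (4R,6R,9S,10S)-4,9-dibromo-10-chloro-1,5,5,9-tetramethylspiro[5.5]undec-1-en-3-one, via lithium dienolate 18 (not isolated), via silyl dienol ether 19 (not isolated)
Conditions: LiN(iPr)2, THF, −78 °C; Me3SiCl; then NBS, −78 to 0 °C
Reagents that add atoms: N-bromosuccinimide, BrN1C(=O)CCC1=O
Why: Kinetic deprotonation of the enone at the α′ carbon C4, silylation and bromination of the silyl dienol ether with NBS give the α′-bromo enone, but ring A sees the two sides of ring B as nearly alike, so only a modest preference for the needed C4 epimer (Br on the C11 side) can be expected, the epimers being separable and interconvertible through the enol.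

Step 14
Reactants: 20 (4R,6R,9S,10S)-4,9-dibromo-10-chloro-1,5,5,9-tetramethylspiro[5.5]undec-1-en-3-one
Product: 21 (3S,4R,6R,9S,10S)-4,9-dibromo-10-chloro-1,5,5,9-tetramethylspiro[5.5]undec-1-en-3-ol (CNP0537910.1)
Conditions: iBu2AlH, CH2Cl2, −78 °C; aq. potassium sodium tartrate
Reagents that add atoms: none
Why: In this 1,2-reduction of the α-bromo enone hydride should add to C3 from the face opposite the neighbouring C4–Br bond and opposite the axial C5 methyl group, which gives the allylic alcohol with OH cis to Br, and the tertiary bromide and secondary chloride do not react at −78 °C.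

**Compound list**

1 | ketoisophorone (2,6,6-trimethylcyclohex-2-ene-1,4-dione) | CC1=CC(=O)CC(C)(C)C1=O | starting material
2 | 7,9,9-trimethyl-1,4-dioxaspiro[4.5]dec-6-en-8-one | CC1=CC2(OCCO2)CC(C)(C)C1=O | intermediate
3 | 7,9,9-trimethyl-8-methylidene-1,4-dioxaspiro[4.5]dec-6-ene | CC1=CC2(OCCO2)CC(C)(C)C1=C | intermediate
4 | trichloroacetyl chloride | ClC(=O)C(Cl)(Cl)Cl | starting material
5 | rac-1,1-dichloro-5,9,9-trimethylspiro[3.5]non-5-ene-2,7-dione 7-ethylene ketal | CC1=CC2(OCCO2)CC(C)(C)C13CC(=O)C3(Cl)Cl | intermediate
6 | 5,9,9-trimethylspiro[3.5]non-5-ene-2,7-dione 7-ethylene ketal | CC1=CC2(OCCO2)CC(C)(C)C13CC(=O)C3 | intermediate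
7 | 1-(trimethylsilyl)propyne | CC#C[Si](C)(C)C | starting material
8 | (6R)-1,5,5,9-tetramethyl-8-(trimethylsilyl)spiro[5.5]undeca-1,8-diene-3,10-dione 3-ethylene ketal | CC1=CC2(OCCO2)CC(C)(C)[C@@]13CC([Si](C)(C)C)=C(C)C(=O)C3 | intermediate
9 | (6S)-1,5,5,9-tetramethylspiro[5.5]undeca-1,8-diene-3,10-dione 3-ethylene ketal | CC1=CC2(OCCO2)CC(C)(C)[C@@]13CC=C(C)C(=O)C3 | intermediate
10 | C10 tosylhydrazone of 9 | CC1=CC2(OCCO2)CC(C)(C)[C@@]13CC=C(C)C(=NNS(=O)(=O)c4ccc(C)cc4)C3 | intermediate
11 | N-(1,3,2-benzodioxaborol-2-yl)-N′-tosylhydrazine at C10 | CC1=CC2(OCCO2)CC(C)(C)[C@@]13CC=C(C)C(N(B4Oc5ccccc5O4)NS(=O)(=O)c6ccc(C)cc6)C3 | intermediate (not isolated)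
12 | C10 allylic diazene | CC1=CC2(OCCO2)CC(C)(C)[C@@]13CC=C(C)C(N=N)C3 | intermediate (not isolated)
13 | (6S)-1,5,5,9-tetramethylspiro[5.5]undeca-1,9-dien-3-one ethylene ketal | CC1=CC2(OCCO2)CC(C)(C)[C@@]13CCC(C)=CC3 | intermediate
14 | (6S)-1,5,5,9-tetramethylspiro[5.5]undeca-1,9-dien-3-one | CC1=CC(=O)CC(C)(C)[C@@]12CCC(C)=CC2 | intermediate
15 | (6S,9S,10R)-9,10-epoxy-1,5,5,9-tetramethylspiro[5.5]undec-1-en-3-one (epoxide oxygen on the ring B face away from C1) | CC1=CC(=O)CC(C)(C)[C@@]12CC[C@]3(C)O[C@@H]3C2 | intermediate
16 | (6S,9S,10S)-10-chloro-9-hydroxy-1,5,5,9-tetramethylspiro[5.5]undec-1-en-3-one (Cl and OH trans) | CC1=CC(=O)CC(C)(C)[C@@]12CC[C@](C)(O)[C@@H](Cl)C2 | intermediate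
17 | (6S,9S,10S)-9-bromo-10-chloro-1,5,5,9-tetramethylspiro[5.5]undec-1-en-3-one (Br and Cl trans) | CC1=CC(=O)CC(C)(C)[C@@]12CC[C@](C)(Br)[C@@H](Cl)C2 | intermediate
18 | lithium dienolate of 17 (C3–O–Li, C3=C4) | [Li+].CC1=CC([O-])=CC(C)(C)[C@@]12CC[C@](C)(Br)[C@@H](Cl)C2 | intermediate (not isolated)
19 | 3-(trimethylsilyloxy)-1,3-diene from 17 | CC1=CC(O[Si](C)(C)C)=CC(C)(C)[C@@]12CC[C@](C)(Br)[C@@H](Cl)C2 | intermediate (not isolated)
20 | (4R,6R,9S,10S)-4,9-dibromo-10-chloro-1,5,5,9-tetramethylspiro[5.5]undec-1-en-3-one | CC1=CC(=O)[C@H](Br)C(C)(C)[C@@]12CC[C@](C)(Br)[C@@H](Cl)C2 | intermediate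
21 | (3S,4R,6R,9S,10S)-4,9-dibromo-10-chloro-1,5,5,9-tetramethylspiro[5.5]undec-1-en-3-ol (OH and Br cis on ring A; Br and Cl trans on ring B) | CC1=C[C@H](O)[C@H](Br)C(C)(C)[C@@]12CC[C@](C)(Br)[C@@H](Cl)C2 | target

**Totals**

Total step count: 14. Longest linear sequence: 14 steps, from 1 to 21.

**Steps most likely to fail**

Step 5 (proposed new method). The nickelacycle may not discriminate the two enantiotopic C–CH2 bonds, so enantioselectivity may be low. The hindered spiro ketone may also react so slowly that alkyne oligomerisation takes over. The fallback sets out from 3 and comes back at 14. Hydrolysis of the ketal of 3 (1 M HCl, THF) should give 3,5,5-trimethyl-4-methylidenecyclohex-2-en-1-one F1. A Diels–Alder reaction of isoprene at the exocyclic alkene of this vinylogous enone, promoted by Me2AlCl in CH2Cl2, is a known way to build the chamigrene skeleton. By the para rule it should place the methyl group on C9 and the alkene at C9=C10, giving racemic 1,5,5,9-tetramethylspiro[5.5]undeca-1,9-dien-3-one F2. Resolution of F2 by preparative chromatography on a chiral stationary phase should give 14, from which steps 10 to 14 follow unchanged.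

Step 12. Ionisation next to the electron-withdrawing C–Cl bond may be slow, so that only the silyl ether forms. The cation may also lose a proton, suffer chlorine migration, or capture bromide on the wrong face. The fallback sets out from 16 and comes back at 17. Dehydration of 16 with SOCl2 and pyridine at −20 °C should give mainly the endocyclic allylic chloride (6S,10S)-10-chloro-1,5,5,9-tetramethylspiro[5.5]undeca-1,8-dien-3-one F3, together with its exocyclic isomer (6S,10S)-10-chloro-1,5,5-trimethyl-9-methylidenespiro[5.5]undec-1-en-3-one F4. Both lead to the same tertiary cation. Ionic Markovnikov hydrobromination with anhydrous HBr in CH2Cl2 at −78 °C should then give 17. Allylic strain against the C9 substituent holds the C10–Cl bond pseudoaxial, so bromide capture anti to chlorine is the kinetically preferred course.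

Step 13. Facial selectivity at C4 may be poor, because control from the ring B stereocentres is remote, and proton exchange may lead to over-bromination. The fallback sets out from 17 and comes back at 20, and it uses reagent control in place of substrate control. Deprotonation with KN(SiMe3)2 in THF at −78 °C and Davis asymmetric enolate hydroxylation follow, using the antipode of (camphorsulfonyl)oxaziridine that hydroxylates C4 on the C7 side of ring A. This should give (4S,6R,9S,10S)-9-bromo-10-chloro-4-hydroxy-1,5,5,9-tetramethylspiro[5.5]undec-1-en-3-one F5. Triflation with Tf2O and pyridine should give the C4 triflate F6. SN2 displacement of this activated α-keto triflate with Bu4NBr in acetone should install bromine with inversion and give 20.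

**Further compounds**

F1 | step 5 | 3,5,5-trimethyl-4-methylidenecyclohex-2-en-1-one | CC1=CC(=O)CC(C)(C)C1=C
F2 | step 5 | rac-1,5,5,9-tetramethylspiro[5.5]undeca-1,9-dien-3-one | CC1=CC(=O)CC(C)(C)C12CCC(C)=CC2
F3 | step 12 | (6S,10S)-10-chloro-1,5,5,9-tetramethylspiro[5.5]undeca-1,8-dien-3-one | CC1=CC(=O)CC(C)(C)[C@@]12CC=C(C)[C@@H](Cl)C2
F4 | step 12 | (6S,10S)-10-chloro-1,5,5-trimethyl-9-methylidenespiro[5.5]undec-1-en-3-one | CC1=CC(=O)CC(C)(C)[C@@]12CCC(=C)[C@@H](Cl)C2
F5 | step 13 | (4S,6R,9S,10S)-9-bromo-10-chloro-4-hydroxy-1,5,5,9-tetramethylspiro[5.5]undec-1-en-3-one | CC1=CC(=O)[C@@H](O)C(C)(C)[C@@]12CC[C@](C)(Br)[C@@H](Cl)C2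
F6 | step 13 | C4 trifluoromethanesulfonate of F5 | CC1=CC(=O)[C@@H](OS(=O)(=O)C(F)(F)F)C(C)(C)[C@@]12CC[C@](C)(Br)[C@@H](Cl)C2
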